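## Retrosynthetic overview

1. Target 25 ⇐ desilylation at O5 and oxidation of C3–OH in the 14-membered hydroxy lactone 23, in which C2 is already fixed.
2. 23 ⇐ ring expansion of a four-membered to a fourteen-membered lactone: the C13–OH of 22 is acylated by the molecule's own β-lactone. Ring order: β-lactone first (step 10), macrolactone second (step 14).
3. 22 ⇐ E-selective cross-metathesis (C10=C11) of vinyl ketone 18 with alcohol 21; 18 ⇐ vinyl–acyl coupling of thioester 17.
4. 17 ⇐ catalytic asymmetric ketene–aldehyde cyclocondensation (C2, C3) of aldehyde 14 with propionyl chloride; 14 ⇐ syn-crotylboration (C4, C5) of aldehyde 7, silylation, ozonolysis.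
5. 7 ⇐ zinc-catalysed sp3–sp3 coupling with inversion (C8 from ethyl (S)-lactate, C6 from (R)-3-bromo-2-methylpropanol); 21 ⇐ syn-crotylboration of propanal; both crotylborations draw on one batch of (Z)-crotylpotassium 9.

Assumption: the target is taken exactly as drawn, (2R,4S,5R,6S,8S,12S,13S) in macrolide numbering (C1 = lactone carbonyl, C13 = ring CH–O), which is used for all locants in the text below.

## Route

Step 1
Reactants: 1 ethyl (S)-lactate
Product: 2 ethyl (2S)-2-[(trifluoromethylsulfonyl)oxy]propanoate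
Conditions: Tf2O, 2,6-lutidine, CH2Cl2, −78 → 0 °C
Reagents that add atoms: trifluoromethanesulfonic anhydride, O=S(=O)(OS(=O)(=O)C(F)(F)F)C(F)(F)F
Why: O-sulfonylation (triflate formation) of the secondary alcohol with retention, which arms the lactate carbon (later C8) for the SN2 coupling of step 3.

Step 2
Reactants: 3 (2R)-3-bromo-2-methylpropan-1-ol
Product: 4 [(2R)-3-bromo-2-methylpropoxy]triethylsilane
Conditions: TESCl, imidazole, CH2Cl2, 0 °C → rt
Reagents that add atoms: chlorotriethylsilane, CC[Si](Cl)(CC)CC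
Why: silyl ether protection of the primary alcohol so that the bromide can be turned into a Grignard reagent; the stereocentre (later C6) is not touched.

Step 3
Reactants: 4 [(2R)-3-bromo-2-methylpropoxy]triethylsilane; 2 ethyl (2S)-2-[(trifluoromethylsulfonyl)oxy]propanoate
Product: 6 ethyl (2S,4S)-2,4-dimethyl-5-(triethylsilyloxy)pentanoate, via Grignard reagent 5 (not isolated)
Conditions: Mg, THF, 50 °C; then ZnCl2 (5 mol%), 2, THF, 0 °C
Reagents that add atoms: none
Why: zinc-catalysed sp3–sp3 cross-coupling of a Grignard reagent with an α-triflyloxy ester, in which the triorganozincate formed in situ displaces triflate by a clean SN2 with inversion and leaves the ester alone at 0 °C, so the (S)-lactate carbon becomes C8 (S) while C6 comes unchanged from 3.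

Step 4
Reactants: 6 ethyl (2S,4S)-2,4-dimethyl-5-(triethylsilyloxy)pentanoate
Product: 7 ethyl (2S,4S)-2,4-dimethyl-5-oxopentanoate
Conditions: (COCl)2, DMSO, CH2Cl2, −78 → −40 °C; Et3N, −78 → 0 °C
Reagents that add atoms: none
Why: Swern oxidation applied directly to the primary triethylsilyl ether (chlorosulfonium-induced desilylation, then ylide fragmentation) gives the C5 aldehyde in one operation, and the low temperature keeps the α-stereocentre C6 intact.

Step 5
Reactants: 8 cis-but-2-ene
Product: 9 (Z)-crotylpotassium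
Conditions: KOtBu, n-BuLi, THF, −78 → −45 °C (15 min), then −78 °C; the cold THF solution is divided by cannula into two portions and used at once in steps 6 and 12
Reagents that add atoms: potassium tert-butoxide, CC(C)(C)[O-].[K+]
Why: Schlosser superbase metalation (n-BuLi/KOtBu) of an allylic C–H of cis-but-2-ene; the (Z)-crotylpotassium holds its geometry at −45 °C and below (the Z form is also the thermodynamically preferred one), so a single batch can feed both crotylborations.

Step 6
Reactants: 7 ethyl (2S,4S)-2,4-dimethyl-5-oxopentanoate; 9 (Z)-crotylpotassium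
Product: 11 ethyl (2S,4S,5R,6R)-5-hydroxy-2,4,6-trimethyloct-7-enoate, via (Z)-crotylbis[(−)-isopinocampheyl]borane 10 (not isolated)
Conditions: 9 (first portion of the solution from step 5), (−)-Ipc2BOMe [from (+)-α-pinene], THF, −78 °C; BF3·OEt2; 7, −78 °C; NaBO3·4H2O, THF/H2O, rt
Reagents that add atoms: none
Why: Brown asymmetric crotylboration, in which the Z-crotylborane reacts through a chair Zimmerman–Traxler transition state (Z geometry gives 4,5-syn) and the (−)-Ipc ligands impose the aldehyde face that gives C5 (R), syn to the C6 methyl (reagent control overriding the anti-Felkin bias of a Z-crotylborane).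

Step 7
Reactants: 11 ethyl (2S,4S,5R,6R)-5-hydroxy-2,4,6-trimethyloct-7-enoate
Product: 12 ethyl (2S,4S,5R,6R)-5-[(tert-butyldimethylsilyl)oxy]-2,4,6-trimethyloct-7-enoate
Conditions: TBSOTf, 2,6-lutidine, CH2Cl2, −78 → 0 °C (crude 11 used at once)
Reagents that add atoms: tert-butyldimethylsilyl trifluoromethanesulfonate, CC(C)(C)[Si](C)(C)OS(=O)(=O)C(F)(F)F
Why: silylation of the hindered secondary alcohol stops O5 from lactonising onto C9 now and onto C1 in step 14, and the robust TBS group does not migrate to O3 later.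

Step 8
Reactants: 12 ethyl (2S,4S,5R,6R)-5-[(tert-butyldimethylsilyl)oxy]-2,4,6-trimethyloct-7-enoate
Product: 13 S-ethyl (2S,4S,5R,6R)-5-[(tert-butyldimethylsilyl)oxy]-2,4,6-trimethyloct-7-enethioate
Conditions: AlMe3, EtSH, CH2Cl2, 0 °C → rt
Reagents that add atoms: ethanethiol, CCS
Why: ester-to-thioester exchange with the aluminium thiolate made from AlMe3 and EtSH gives the acyl donor for the ketone synthesis of step 11 without epimerising C8.

Step 9
Reactants: 13 S-ethyl (2S,4S,5R,6R)-5-[(tert-butyldimethylsilyl)oxy]-2,4,6-trimethyloct-7-enethioate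
Product: 14 S-ethyl (2S,4S,5R,6S)-5-[(tert-butyldimethylsilyl)oxy]-2,4,6-trimethyl-7-oxoheptanethioate
Conditions: O3, CH2Cl2, −78 °C; PPh3, −78 °C → rt
Reagents that add atoms: ozone, [O-][O+]=O
Why: ozonolysis with reductive work-up cleaves the only alkene to the C3 aldehyde, and no stereocentre is touched (the descriptor at C4 changes only by priority).

Step 10
Reactants: 14 S-ethyl (2S,4S,5R,6S)-5-[(tert-butyldimethylsilyl)oxy]-2,4,6-trimethyl-7-oxoheptanethioate; 15 propanoyl chloride
Product: 17 S-ethyl (2S,4S,5R,6R)-5-[(tert-butyldimethylsilyl)oxy]-2,4-dimethyl-6-[(2S,3R)-3-methyl-4-oxooxetan-2-yl]heptanethioate, via methylketene 16 (not isolated)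
Conditions: 15 (slow addition), O-trimethylsilylquinine (10 mol%), LiClO4, iPr2NEt, CH2Cl2/Et2O, −78 °C
Reagents that add atoms: none
Why: cinchona alkaloid–LiClO4 catalysed acyl halide–aldehyde cyclocondensation (stepwise aldol–lactonisation of the quinine-bound ammonium enolate of methylketene), in which the catalyst sets C2 (R) and the closed lithium-bridged transition state gives the cis β-lactone with C3 (S), anti to the C4 methyl (the matched anti-Felkin sense for a Z-enolate-type addition).

Step 11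
Reactants: 17 S-ethyl (2S,4S,5R,6R)-5-[(tert-butyldimethylsilyl)oxy]-2,4-dimethyl-6-[(2S,3R)-3-methyl-4-oxooxetan-2-yl]heptanethioate
Product: 18 (3R,4S)-4-[(2R,3R,4S,6S)-3-[(tert-butyldimethylsilyl)oxy]-4,6-dimethyl-7-oxonon-8-en-2-yl]-3-methyloxetan-2-one
Conditions: tributyl(vinyl)stannane, Pd2(dba)3 (2.5 mol%), P(2-furyl)3 (10 mol%), Cu(O2PPh2) (1.3 equiv), THF, 50 °C
Reagents that add atoms: tributyl(vinyl)stannane, C=C[Sn](CCCC)(CCCC)CCCC
Why: Liebeskind–Srogl-type ketone synthesis (palladium-catalysed, copper-carboxylate-mediated thioester–stannane coupling) runs under neutral conditions that leave the β-lactone, the silyl ether and C8 untouched and bind the thiolate as CuSEt so that it cannot add to the vinyl ketone.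

Step 12
Reactants: 19 propanal; 9 (Z)-crotylpotassium
Product: 21 (3S,4S)-4-methylhex-5-en-3-ol, via (Z)-crotylbis[(+)-isopinocampheyl]borane 20 (not isolated)
Conditions: 9 (second portion of the solution from step 5), (+)-Ipc2BOMe [from (−)-α-pinene], THF, −78 °C; BF3·OEt2; 19, −78 °C; NaBO3·4H2O, THF/H2O, rt
Reagents that add atoms: none
Why: Brown crotylboration with the enantiomeric Ipc reagent, where Z geometry gives the syn product through the chair transition state and the (+)-Ipc ligands give the (3S,4S) alcohol, whose two centres become C13 and C12.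

Step 13
Reactants: 18 (3R,4S)-4-[(2R,3R,4S,6S)-3-[(tert-butyldimethylsilyl)oxy]-4,6-dimethyl-7-oxonon-8-en-2-yl]-3-methyloxetan-2-one; 21 (3S,4S)-4-methylhex-5-en-3-ol
Product: 22 (3R,4S)-4-[(2R,3R,4S,6S,8E,10S,11S)-3-[(tert-butyldimethylsilyl)oxy]-11-hydroxy-4,6,10-trimethyl-7-oxotridec-8-en-2-yl]-3-methyloxetan-2-one
Conditions: second-generation Hoveyda–Grubbs catalyst RuCl2(H2IMes)(=CH-C6H4-2-OiPr) (5 mol%), 21 (3 equiv), CH2Cl2, 40 °C
Reagents that add atoms: none
Why: olefin cross-metathesis between the electron-poor vinyl ketone and an excess of the terminal alkene gives the cross product as the thermodynamically favoured E-enone, and the β-lactone and the free hydroxyl are tolerated.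

Step 14
Reactants: 22 (3R,4S)-4-[(2R,3R,4S,6S,8E,10S,11S)-3-[(tert-butyldimethylsilyl)oxy]-11-hydroxy-4,6,10-trimethyl-7-oxotridec-8-en-2-yl]-3-methyloxetan-2-one
Product: 23 (3R,4S,5R,6R,7S,9S,11E,13S,14S)-6-[(tert-butyldimethylsilyl)oxy]-14-ethyl-4-hydroxy-3,5,7,9,13-pentamethyl-1-oxacyclotetradec-11-ene-2,10-dione
Conditions: Zn[N(SiMe3)2][(ArNCMe)2CH] (Ar = 2,6-iPr2C6H3, 10 mol%), toluene, 1 mM (slow addition of 22), 25 °C
Reagents that add atoms: none
Why: Proposed new method: the zinc alkoxide formed from the C13–OH adds intramolecularly to the strained β-lactone carbonyl and the tetrahedral intermediate collapses with acyl–oxygen cleavage (about 23 kcal/mol of ring strain released), which enlarges the four-membered lactone to the 14-membered one with O13–C1 in place of O3–C1, leaves C2 untouched and C3 retained, and the C3 zinc alkoxide then takes a proton from the next substrate molecule to turn the catalyst over, high dilution favouring ring expansion over oligomerisation; closest known reactions are the coordination–insertion ring-opening polymerisation of β-butyrolactone by β-diketiminate zinc alkoxides and translactonisation ring enlargements of hydroxyalkyl lactones.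

Step 15
Reactants: 23 (3R,4S,5R,6R,7S,9S,11E,13S,14S)-6-[(tert-butyldimethylsilyl)oxy]-14-ethyl-4-hydroxy-3,5,7,9,13-pentamethyl-1-oxacyclotetradec-11-ene-2,10-dione
Product: 24 (3R,5S,6R,7S,9S,11E,13S,14S)-6-[(tert-butyldimethylsilyl)oxy]-14-ethyl-3,5,7,9,13-pentamethyl-1-oxacyclotetradec-11-ene-2,4,10-trione
Conditions: Dess–Martin periodinane, pyridine, CH2Cl2, 0 °C → rt
Reagents that add atoms: none
Why: Dess–Martin oxidation of the only free hydroxyl (C3) under buffered, non-enolising conditions gives the β-keto lactone with the C2 configuration from step 10 unchanged.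

Step 16
Reactants: 24 (3R,5S,6R,7S,9S,11E,13S,14S)-6-[(tert-butyldimethylsilyl)oxy]-14-ethyl-3,5,7,9,13-pentamethyl-1-oxacyclotetradec-11-ene-2,4,10-trione
Product: 25 (3R,5S,6R,7S,9S,11E,13S,14S)-14-ethyl-6-hydroxy-3,5,7,9,13-pentamethyl-1-oxacyclotetradec-11-ene-2,4,10-trione
Conditions: HF·pyridine, pyridine, THF, 0 °C → rt
Reagents that add atoms: none
Why: acidic fluoride desilylation frees the C5 hydroxyl without any base, so the epimerisable C2 and C8 centres and the β-hydroxy ketone survive.

## Compound list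

1 | ethyl (S)-lactate | C[C@H](O)C(=O)OCC | starting material
2 | ethyl (2S)-2-[(trifluoromethylsulfonyl)oxy]propanoate | C[C@H](OS(=O)(=O)C(F)(F)F)C(=O)OCC | intermediate
3 | (2R)-3-bromo-2-methylpropan-1-ol | OC[C@@H](C)CBr | starting material
4 | [(2R)-3-bromo-2-methylpropoxy]triethylsilane | CC[Si](CC)(CC)OC[C@@H](C)CBr | intermediate
5 | [(2R)-2-methyl-3-(triethylsilyloxy)propyl]magnesium bromide (Grignard reagent) | CC[Si](CC)(CC)OC[C@@H](C)C[Mg]Br | intermediate
6 | ethyl (2S,4S)-2,4-dimethyl-5-(triethylsilyloxy)pentanoate | CC[Si](CC)(CC)OC[C@@H](C)C[C@H](C)C(=O)OCC | intermediate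
7 | ethyl (2S,4S)-2,4-dimethyl-5-oxopentanoate | O=C[C@@H](C)C[C@H](C)C(=O)OCC | intermediate
8 | cis-but-2-ene | C/C=C\C | starting material
9 | (Z)-crotylpotassium | C/C=C\[CH2-].[K+] | intermediate
10 | (Z)-crotylbis[(−)-isopinocampheyl]borane | C/C=C\CB([C@@H]1C[C@@H]2C[C@H]([C@H]1C)C2(C)C)[C@@H]1C[C@@H]2C[C@H]([C@H]1C)C2(C)C | intermediate
11 | ethyl (2S,4S,5R,6R)-5-hydroxy-2,4,6-trimethyloct-7-enoate | C=C[C@@H](C)[C@H](O)[C@@H](C)C[C@H](C)C(=O)OCC | intermediate
12 | ethyl (2S,4S,5R,6R)-5-[(tert-butyldimethylsilyl)oxy]-2,4,6-trimethyloct-7-enoate | C=C[C@@H](C)[C@H](O[Si](C)(C)C(C)(C)C)[C@@H](C)C[C@H](C)C(=O)OCC | intermediate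
13 | S-ethyl (2S,4S,5R,6R)-5-[(tert-butyldimethylsilyl)oxy]-2,4,6-trimethyloct-7-enethioate | C=C[C@@H](C)[C@H](O[Si](C)(C)C(C)(C)C)[C@@H](C)C[C@H](C)C(=O)SCC | intermediate
14 | S-ethyl (2S,4S,5R,6S)-5-[(tert-butyldimethylsilyl)oxy]-2,4,6-trimethyl-7-oxoheptanethioate | O=C[C@@H](C)[C@H](O[Si](C)(C)C(C)(C)C)[C@@H](C)C[C@H](C)C(=O)SCC | intermediate
15 | propanoyl chloride | CCC(=O)Cl | starting material
16 | methylketene | CC=C=O | intermediate
17 | S-ethyl (2S,4S,5R,6R)-5-[(tert-butyldimethylsilyl)oxy]-2,4-dimethyl-6-[(2S,3R)-3-methyl-4-oxooxetan-2-yl]heptanethioate | O=C1O[C@@H]([C@@H](C)[C@H](O[Si](C)(C)C(C)(C)C)[C@@H](C)C[C@H](C)C(=O)SCC)[C@H]1C | intermediate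
18 | (3R,4S)-4-[(2R,3R,4S,6S)-3-[(tert-butyldimethylsilyl)oxy]-4,6-dimethyl-7-oxonon-8-en-2-yl]-3-methyloxetan-2-one | O=C1O[C@@H]([C@@H](C)[C@H](O[Si](C)(C)C(C)(C)C)[C@@H](C)C[C@H](C)C(=O)C=C)[C@H]1C | intermediate
19 | propanal | CCC=O | starting material
20 | (Z)-crotylbis[(+)-isopinocampheyl]borane | C/C=C\CB([C@H]1C[C@H]2C[C@@H]([C@@H]1C)C2(C)C)[C@H]1C[C@H]2C[C@@H]([C@@H]1C)C2(C)C | intermediate
21 | (3S,4S)-4-methylhex-5-en-3-ol | C=C[C@H](C)[C@@H](O)CC | intermediate
22 | (3R,4S)-4-[(2R,3R,4S,6S,8E,10S,11S)-3-[(tert-butyldimethylsilyl)oxy]-11-hydroxy-4,6,10-trimethyl-7-oxotridec-8-en-2-yl]-3-methyloxetan-2-one | O=C1O[C@@H]([C@@H](C)[C@H](O[Si](C)(C)C(C)(C)C)[C@@H](C)C[C@H](C)C(=O)/C=C/[C@H](C)[C@@H](O)CC)[C@H]1C | intermediate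
23 | (3R,4S,5R,6R,7S,9S,11E,13S,14S)-6-[(tert-butyldimethylsilyl)oxy]-14-ethyl-4-hydroxy-3,5,7,9,13-pentamethyl-1-oxacyclotetradec-11-ene-2,10-dione | CC[C@@H]1OC(=O)[C@H](C)[C@@H](O)[C@@H](C)[C@H](O[Si](C)(C)C(C)(C)C)[C@@H](C)C[C@H](C)C(=O)/C=C/[C@@H]1C | intermediate
24 | (3R,5S,6R,7S,9S,11E,13S,14S)-6-[(tert-butyldimethylsilyl)oxy]-14-ethyl-3,5,7,9,13-pentamethyl-1-oxacyclotetradec-11-ene-2,4,10-trione | CC[C@@H]1OC(=O)[C@H](C)C(=O)[C@@H](C)[C@H](O[Si](C)(C)C(C)(C)C)[C@@H](C)C[C@H](C)C(=O)/C=C/[C@@H]1C | intermediate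
25 | (3R,5S,6R,7S,9S,11E,13S,14S)-14-ethyl-6-hydroxy-3,5,7,9,13-pentamethyl-1-oxacyclotetradec-11-ene-2,4,10-trione (CNP0143276.2) | CC[C@@H]1OC(=O)[C@H](C)C(=O)[C@@H](C)[C@H](O)[C@@H](C)C[C@H](C)C(=O)/C=C/[C@@H]1C | target

## Step count and risks

Total step count: 16. Longest linear sequence: 13 steps (3 → 4 → 6 → 7 → 11 → 12 → 13 → 14 → 17 → 18 → 22 → 23 → 24 → 25; steps 2–4, 6–11 and 13–16).

The three steps most likely to fail:

1. Step 14, the new ring expansion. It may give oligomers by intermolecular ring opening, or stall on the hindered secondary alkoxide. Fallback with known chemistry, closing the ring by metathesis instead: it sets out from 17 and 21. The lithium alkoxide of 21 (n-BuLi, THF, −78 °C) opens the strained β-lactone of 17 at the acyl carbon, faster than it attacks the thioester, and gives the ring-opened hydroxy ester thioester F1. The thioester–vinylstannane coupling of step 11 converts it into the vinyl ketone diene F2. Ring-closing metathesis (second-generation Hoveyda–Grubbs catalyst RuCl2(H2IMes)(=CH-C6H4-2-OiPr), CH2Cl2, 1 mM, 40 °C) then closes C10=C11 and comes back to the route at 23.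

2. Step 10, the catalytic ketene–aldehyde cyclocondensation on a hindered α-methyl-β-silyloxy aldehyde. Conversion or cis selectivity may be low. Fallback, setting C2 and C3 by crotylboration and closing the β-lactone afterwards: it sets out from 14. Brown crotylboration with borane 20, made as in step 12 from a further portion of 9 (the matched, anti-Felkin case for a Z-crotylborane; ethanolamine work-up to spare the thioester), gives the homoallylic alcohol F3. Ozonolysis (O3; PPh3) gives the β-hydroxy aldehyde F4. Pinnick oxidation (NaClO2, NaH2PO4, 2-methylbut-2-ene) gives the β-hydroxy acid F5. Carboxyl activation with PhSO2Cl in pyridine at 0 °C lactonises it with retention at C3 and comes back to the route at 17.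

3. Step 6, the crotylboration in the reagent-controlled sense against the aldehyde's own bias. The diastereomer ratio may be modest, and the δ-hydroxy ester can lactonise during the oxidative work-up. Fallback, substrate control through an open transition state: it sets out from 7. Crotyltributylstannane and BF3·OEt2 in CH2Cl2 at −78 °C add syn- and Felkin-selectively with a neutral work-up, and come back to the route at 11 directly. This fallback makes no new compound (F0).

## Further compounds

F1 | step 14 | (3S,4S)-4-methylhex-5-en-3-yl (2R,3S,4R,5R,6S,8S)-5-[(tert-butyldimethylsilyl)oxy]-9-(ethylsulfanyl)-3-hydroxy-2,4,6,8-tetramethyl-9-oxononanoate | CC[C@H](OC(=O)[C@H](C)[C@@H](O)[C@@H](C)[C@H](O[Si](C)(C)C(C)(C)C)[C@@H](C)C[C@H](C)C(=O)SCC)[C@@H](C)C=C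
F2 | step 14 | (3S,4S)-4-methylhex-5-en-3-yl (2R,3S,4R,5R,6S,8S)-5-[(tert-butyldimethylsilyl)oxy]-3-hydroxy-2,4,6,8-tetramethyl-9-oxoundec-10-enoate | CC[C@H](OC(=O)[C@H](C)[C@@H](O)[C@@H](C)[C@H](O[Si](C)(C)C(C)(C)C)[C@@H](C)C[C@H](C)C(=O)C=C)[C@@H](C)C=C
F3 | step 10 | S-ethyl (2S,4S,5R,6R,7R,8S)-5-[(tert-butyldimethylsilyl)oxy]-7-hydroxy-2,4,6,8-tetramethyldec-9-enethioate | C=C[C@H](C)[C@@H](O)[C@@H](C)[C@H](O[Si](C)(C)C(C)(C)C)[C@@H](C)C[C@H](C)C(=O)SCC
F4 | step 10 | S-ethyl (2S,4S,5R,6R,7S,8R)-5-[(tert-butyldimethylsilyl)oxy]-7-hydroxy-2,4,6,8-tetramethyl-9-oxononanethioate | O=C[C@H](C)[C@@H](O)[C@@H](C)[C@H](O[Si](C)(C)C(C)(C)C)[C@@H](C)C[C@H](C)C(=O)SCC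
F5 | step 10 | (2R,3S,4R,5R,6S,8S)-5-[(tert-butyldimethylsilyl)oxy]-9-(ethylsulfanyl)-3-hydroxy-2,4,6,8-tetramethyl-9-oxononanoic acid | OC(=O)[C@H](C)[C@@H](O)[C@@H](C)[C@H](O[Si](C)(C)C(C)(C)C)[C@@H](C)C[C@H](C)C(=O)SCC
F0 | step 6 | none | none
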